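Everything rests on cutting ring B between C1′ and C6′. In ring B the ether carbon C1′ lies between the hydroxyl-bearing C2′ and the hydroxymethyl-bearing C6′, with the methyl group para to it at C4′; read with C2′ and C6′ as carbonyl carbons, this is a 2-aryloxy-5-methylcyclohexane-1,3-dione. The key step, an intramolecular Claisen condensation, closes that dione in one operation from an acyclic precursor in which the crowded diaryl ether oxygen already sits on an sp3 carbon: the ring A ether of methyl 6-hydroxy-3-methyl-5-oxohexanoate, carrying the silylated (S)-carbinol and a tert-butyl benzoate that cannot act as a rival acyl acceptor. Enol triflation, hydroxymethylation and dehydrogenation then complete ring B.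

Key step: step 9

Remark: the methyl-bearing carbon of the six-carbon fragment is used as the racemate, so every intermediate between the ether formation and the aromatisation of ring B is a pair of epimers at that carbon (drawn without a descriptor); the pair converges when ring B becomes aromatic.

Remark: (S)-BINOL is assumed to deliver the (S)-carbinol in step 2, by analogy with titanium–BINOLate additions to simple aromatic aldehydes; configuration and enantiomeric purity would be checked (Mosher esters, chiral HPLC) before going on.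

Step 1
Reactants: 1 4-hydroxy-2-methoxybenzaldehyde
Product: 2 4-[(benzyloxy)methoxy]-2-methoxybenzaldehyde
Conditions: BOMCl, K2CO3, DMF, 0 °C → rt
Reagents that add atoms: benzyl chloromethyl ether, ClCOCc1ccccc1
Why: Williamson-type O-alkylation of the acidic para-formyl phenoxide by a reactive α-chloro ether should be clean, and the benzyloxymethyl acetal is chosen because it later directs ortho-lithiation and is removed by neutral hydrogenolysis.

Step 2
Reactants: 2 4-[(benzyloxy)methoxy]-2-methoxybenzaldehyde; 3 isobutylmagnesium bromide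
Product: 4 (1S)-1-{4-[(benzyloxy)methoxy]-2-methoxyphenyl}-3-methylbutan-1-ol
Conditions: 3 premixed with bis[2-(dimethylamino)ethyl] ether, (S)-BINOL ((S)-1,1′-bi-2-naphthol, 15 mol %), Ti(OiPr)4, MTBE, 0 °C → rt; aq NH4Cl
Reagents that add atoms: none
Why: Titanium–BINOLate-catalysed enantioselective 1,2-addition of an alkyl Grignard reagent (tamed by the chelating amino ether) to an aromatic aldehyde, in which the (S)-BINOL–titanium complex differentiates the two aldehyde faces and should set the (S)-carbinol.

Step 3
Reactants: 4 (1S)-1-{4-[(benzyloxy)methoxy]-2-methoxyphenyl}-3-methylbutan-1-ol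
Product: 5 {(1S)-1-{4-[(benzyloxy)methoxy]-2-methoxyphenyl}-3-methylbutoxy}(tert-butyl)dimethylsilane
Conditions: TBSCl, imidazole, DMF, rt
Reagents that add atoms: tert-butyldimethylsilyl chloride, CC(C)(C)[Si](C)(C)Cl
Why: Standard imidazole-promoted silylation of a secondary benzylic alcohol, which breaks no bond at the stereocentre and gives an ether stable to organolithium, alkoxide and palladium chemistry.

Step 4
Reactants: 5 {(1S)-1-{4-[(benzyloxy)methoxy]-2-methoxyphenyl}-3-methylbutoxy}(tert-butyl)dimethylsilane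
Product: 7 tert-butyl 6-[(benzyloxy)methoxy]-3-[(1S)-1-{[tert-butyl(dimethyl)silyl]oxy}-3-methylbutyl]-2-methoxybenzoate, via the aryllithium 6 (not isolated)
Conditions: n-BuLi, TMEDA, THF, −78 → 0 °C; Boc2O, −78 °C → rt
Reagents that add atoms: di-tert-butyl dicarbonate, CC(C)(C)OC(=O)OC(=O)OC(C)(C)C
Why: Directed ortho-metalation should occur at the one ring C–H flanked by both the methoxy and the acetal oxygen, and acylation of the aryllithium by Boc2O gives directly a tert-butyl benzoate, an ester too hindered to serve as an acyl acceptor in step 9.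

Step 5
Reactants: 7 tert-butyl 6-[(benzyloxy)methoxy]-3-[(1S)-1-{[tert-butyl(dimethyl)silyl]oxy}-3-methylbutyl]-2-methoxybenzoate
Product: 8 tert-butyl 3-[(1S)-1-{[tert-butyl(dimethyl)silyl]oxy}-3-methylbutyl]-6-hydroxy-2-methoxybenzoate
Conditions: H2 (1 atm), 10 % Pd/C, EtOAc, rt
Reagents that add atoms: none
Why: Catalytic hydrogenolysis of the benzyl C–O bond leaves a hemiformal that loses formaldehyde to the phenol under neutral conditions that should spare the silyl ether and the tert-butyl ester.

Step 6
Reactants: 9 3-methylglutaric anhydride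
Product: 10 5-methoxy-3-methyl-5-oxopentanoic acid (racemic)
Conditions: MeOH, reflux
Reagents that add atoms: methanol, CO
Why: Methanolysis of a symmetric cyclic anhydride (nucleophilic acyl substitution) can give only one half ester, and its racemic methyl-bearing carbon is of no consequence.

Step 7
Reactants: 10 5-methoxy-3-methyl-5-oxopentanoic acid
Product: 13 methyl 6-bromo-3-methyl-5-oxohexanoate (racemic), via acid chloride 11 (not isolated), via diazoketone 12 (not isolated)
Conditions: (COCl)2, DMF (cat.), CH2Cl2, 0 °C → rt; evaporate; TMSCHN2, THF/MeCN, 0 °C; 48 % aq HBr, 0 °C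
Reagents that add atoms: (trimethylsilyl)diazomethane, C[Si](C)(C)C=[N+]=[N-]; hydrogen bromide, Br
Why: The acid chloride acylates the diazoalkane to the α-diazo ketone (first stage of an Arndt–Eistert sequence), which HBr protonates on carbon and substitutes with loss of dinitrogen to give the bromomethyl ketone while the methyl ester stays untouched.

Step 8
Reactants: 8 tert-butyl 3-[(1S)-1-{[tert-butyl(dimethyl)silyl]oxy}-3-methylbutyl]-6-hydroxy-2-methoxybenzoate; 13 methyl 6-bromo-3-methyl-5-oxohexanoate
Product: 14 tert-butyl 3-[(1S)-1-{[tert-butyl(dimethyl)silyl]oxy}-3-methylbutyl]-2-methoxy-6-[(6-methoxy-4-methyl-2,6-dioxohexyl)oxy]benzoate (both epimers at the methyl-bearing carbon)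
Conditions: K2CO3, acetone, rt
Reagents that add atoms: none
Why: Williamson ether synthesis in which the phenoxide displaces bromide from the highly SN2-reactive α-bromo ketone under carbonate conditions too mild to drive condensation of the product, so the crowded ether oxygen is installed at an sp3 carbon.

Step 9
Reactants: 14 tert-butyl 3-[(1S)-1-{[tert-butyl(dimethyl)silyl]oxy}-3-methylbutyl]-2-methoxy-6-[(6-methoxy-4-methyl-2,6-dioxohexyl)oxy]benzoate
Product: 15 tert-butyl 3-[(1S)-1-{[tert-butyl(dimethyl)silyl]oxy}-3-methylbutyl]-2-methoxy-6-[(4-methyl-2,6-dioxocyclohexyl)oxy]benzoate (predominantly as its enol)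
Conditions: KOtBu (2.2 equiv), THF (0.02 M), 0 °C → rt; 1 M aq HCl to pH 4, 0 °C
Reagents that add atoms: none
Why: Reversible enolisation by KOtBu gives the enolate at the aryloxy-bearing methylene of the ketone, whose carbon adds to the methyl ester carbonyl and expels methoxide, forming the C1′–C6′ bond; the resulting 2-aryloxy-1,3-dione is deprotonated at once to its diketonate, which makes the condensation irreversible. The closest known reaction type is the base-mediated intramolecular Claisen (Dieckmann-type) cyclisation of 5-oxoalkanoates to cyclohexane-1,3-diones. Ring B closes in the 6-(enolexo)-exo-trig mode. No lasting stereocentre is created, because C1′ is enolised in the product and the methyl-bearing carbon lies on the time-averaged mirror plane of the dione, so both epimers of 14 should converge on one compound. The step needs site selectivity between the two ketone enolates and acceptor selectivity between the two esters: the enolate on the far side of the ketone could only close a four-membered ring and re-equilibrates, whereas the benzoate ortho to the aryloxy group, which as a primary ester would offer the same enolate a 5-exo closure to a 3-hydroxybenzofuran, is here a tert-butyl ester and hence a poor acceptor (the usual methyl-over-tert-butyl discrimination of Dieckmann chemistry). High dilution suppresses intermolecular condensation, and the silyl ether is inert to alkoxide.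

Step 10
Reactants: 15 tert-butyl 3-[(1S)-1-{[tert-butyl(dimethyl)silyl]oxy}-3-methylbutyl]-2-methoxy-6-[(4-methyl-2,6-dioxocyclohexyl)oxy]benzoate
Product: 16 tert-butyl 3-[(1S)-1-{[tert-butyl(dimethyl)silyl]oxy}-3-methylbutyl]-2-methoxy-6-[(4-methyl-6-oxo-2-{[(trifluoromethyl)sulfonyl]oxy}cyclohex-1-en-1-yl)oxy]benzoate (both epimers at the methyl-bearing carbon)
Conditions: Tf2O, Et3N, CH2Cl2, −78 °C
Reagents that add atoms: trifluoromethanesulfonic anhydride, O=S(=O)(OS(=O)(=O)C(F)(F)F)C(F)(F)F
Why: O-Sulfonylation of the enol of a cyclic 1,3-dione gives the vinylogous triflate, and since the two carbonyls are equivalent and the product has no acidic enol left, a single monotriflate should result.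

Step 11
Reactants: 16 tert-butyl 3-[(1S)-1-{[tert-butyl(dimethyl)silyl]oxy}-3-methylbutyl]-2-methoxy-6-[(4-methyl-6-oxo-2-{[(trifluoromethyl)sulfonyl]oxy}cyclohex-1-en-1-yl)oxy]benzoate
Product: 17 tert-butyl 3-[(1S)-1-{[tert-butyl(dimethyl)silyl]oxy}-3-methylbutyl]-6-{[2-(hydroxymethyl)-4-methyl-6-oxocyclohex-1-en-1-yl]oxy}-2-methoxybenzoate (both epimers at the methyl-bearing carbon)
Conditions: Bu3SnCH2OH, Pd(PPh3)4 (5 mol %), LiCl, 1,4-dioxane, 90 °C
Reagents that add atoms: (tributylstannyl)methanol, CCCC[Sn](CCCC)(CCCC)CO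
Why: Stille cross-coupling in which zerovalent palladium inserts readily into the electron-poor enol triflate, chloride assists transfer of the hydroxymethyl group from tin, and reductive elimination forms the C6′–CH2OH bond.

Step 12
Reactants: 17 tert-butyl 3-[(1S)-1-{[tert-butyl(dimethyl)silyl]oxy}-3-methylbutyl]-6-{[2-(hydroxymethyl)-4-methyl-6-oxocyclohex-1-en-1-yl]oxy}-2-methoxybenzoate
Product: 20 tert-butyl 3-[(1S)-1-{[tert-butyl(dimethyl)silyl]oxy}-3-methylbutyl]-6-[2-hydroxy-6-(hydroxymethyl)-4-methylphenoxy]-2-methoxybenzoate, via bis(trimethylsilyl) dienol ether 18 (not isolated), via trimethylsilyl ether phenol 19 (not isolated)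
Conditions: LiN(iPr)2 (2.3 equiv), THF, −78 °C; TMSCl, −78 → 0 °C; evaporate; Pd(OAc)2 (1.2 equiv), MeCN, rt; K2CO3 (cat.), MeOH, 0 °C
Reagents that add atoms: none
Why: Saegusa–Ito dehydrogenation, in which the alkoxide and the cross-conjugated enolate are trapped as the bis(trimethylsilyl) derivative, Pd(OAc)2 turns the silyl dienol ether into a palladium enolate that loses a β-hydride, the cyclohexadienone tautomerises to the phenol, and methanolysis removes the remaining primary trimethylsilyl ether.

Step 13
Reactants: 20 tert-butyl 3-[(1S)-1-{[tert-butyl(dimethyl)silyl]oxy}-3-methylbutyl]-6-[2-hydroxy-6-(hydroxymethyl)-4-methylphenoxy]-2-methoxybenzoate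
Product: 22 6-[2-hydroxy-6-(hydroxymethyl)-4-methylphenoxy]-3-[(1S)-1-hydroxy-3-methylbutyl]-2-methoxybenzoic acid, via tris(trimethylsilyl) derivative 21 (not isolated)
Conditions: TMSOTf, 2,6-lutidine, CH2Cl2, 0 °C → rt; evaporate; Bu4NF, THF, rt; aq NH4Cl, then pH 4 buffer
Reagents that add atoms: none
Why: Silyl triflate-mediated cleavage of the tert-butyl ester (O-silylation and loss of isobutene under lutidine buffering, the non-protic conditions under which benzylic silyl ethers are themselves made) followed by fluoride desilylation should release acid, phenol and both alcohols without exposing the ionisable benzylic carbinol to Brønsted acid or touching the stereocentre.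

Compound list

1 | 4-hydroxy-2-methoxybenzaldehyde | COc1cc(O)ccc1C=O | starting material
2 | 4-[(benzyloxy)methoxy]-2-methoxybenzaldehyde | COc1cc(OCOCc2ccccc2)ccc1C=O | intermediate
3 | isobutylmagnesium bromide | CC(C)C[Mg]Br | starting material
4 | (1S)-1-{4-[(benzyloxy)methoxy]-2-methoxyphenyl}-3-methylbutan-1-ol | COc1cc(OCOCc2ccccc2)ccc1[C@@H](O)CC(C)C | intermediate
5 | {(1S)-1-{4-[(benzyloxy)methoxy]-2-methoxyphenyl}-3-methylbutoxy}(tert-butyl)dimethylsilane | COc1cc(OCOCc2ccccc2)ccc1[C@@H](O[Si](C)(C)C(C)(C)C)CC(C)C | intermediate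
6 | {6-[(benzyloxy)methoxy]-3-[(1S)-1-{[tert-butyl(dimethyl)silyl]oxy}-3-methylbutyl]-2-methoxyphenyl}lithium | COc1c([C@@H](O[Si](C)(C)C(C)(C)C)CC(C)C)ccc(OCOCc2ccccc2)c1[Li] | intermediate (not isolated)
7 | tert-butyl 6-[(benzyloxy)methoxy]-3-[(1S)-1-{[tert-butyl(dimethyl)silyl]oxy}-3-methylbutyl]-2-methoxybenzoate | COc1c([C@@H](O[Si](C)(C)C(C)(C)C)CC(C)C)ccc(OCOCc2ccccc2)c1C(=O)OC(C)(C)C | intermediate
8 | tert-butyl 3-[(1S)-1-{[tert-butyl(dimethyl)silyl]oxy}-3-methylbutyl]-6-hydroxy-2-methoxybenzoate | COc1c([C@@H](O[Si](C)(C)C(C)(C)C)CC(C)C)ccc(O)c1C(=O)OC(C)(C)C | intermediate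
9 | 3-methylglutaric anhydride | CC1CC(=O)OC(=O)C1 | starting material
10 | 5-methoxy-3-methyl-5-oxopentanoic acid (racemic) | COC(=O)CC(C)CC(=O)O | intermediate
11 | methyl 5-chloro-3-methyl-5-oxopentanoate (racemic) | COC(=O)CC(C)CC(=O)Cl | intermediate (not isolated)
12 | methyl 6-diazo-3-methyl-5-oxohexanoate (racemic) | COC(=O)CC(C)CC(=O)C=[N+]=[N-] | intermediate (not isolated)
13 | methyl 6-bromo-3-methyl-5-oxohexanoate (racemic) | COC(=O)CC(C)CC(=O)CBr | intermediate
14 | tert-butyl 3-[(1S)-1-{[tert-butyl(dimethyl)silyl]oxy}-3-methylbutyl]-2-methoxy-6-[(6-methoxy-4-methyl-2,6-dioxohexyl)oxy]benzoate (both epimers at the methyl-bearing carbon) | COc1c([C@@H](O[Si](C)(C)C(C)(C)C)CC(C)C)ccc(OCC(=O)CC(C)CC(=O)OC)c1C(=O)OC(C)(C)C | intermediate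
15 | tert-butyl 3-[(1S)-1-{[tert-butyl(dimethyl)silyl]oxy}-3-methylbutyl]-2-methoxy-6-[(4-methyl-2,6-dioxocyclohexyl)oxy]benzoate (drawn as the diketone) | COc1c([C@@H](O[Si](C)(C)C(C)(C)C)CC(C)C)ccc(OC2C(=O)CC(C)CC2=O)c1C(=O)OC(C)(C)C | intermediate
16 | tert-butyl 3-[(1S)-1-{[tert-butyl(dimethyl)silyl]oxy}-3-methylbutyl]-2-methoxy-6-[(4-methyl-6-oxo-2-{[(trifluoromethyl)sulfonyl]oxy}cyclohex-1-en-1-yl)oxy]benzoate (both epimers at the methyl-bearing carbon) | COc1c([C@@H](O[Si](C)(C)C(C)(C)C)CC(C)C)ccc(OC2=C(OS(=O)(=O)C(F)(F)F)CC(C)CC2=O)c1C(=O)OC(C)(C)C | intermediate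
17 | tert-butyl 3-[(1S)-1-{[tert-butyl(dimethyl)silyl]oxy}-3-methylbutyl]-6-{[2-(hydroxymethyl)-4-methyl-6-oxocyclohex-1-en-1-yl]oxy}-2-methoxybenzoate (both epimers at the methyl-bearing carbon) | COc1c([C@@H](O[Si](C)(C)C(C)(C)C)CC(C)C)ccc(OC2=C(CO)CC(C)CC2=O)c1C(=O)OC(C)(C)C | intermediate
18 | tert-butyl 3-[(1S)-1-{[tert-butyl(dimethyl)silyl]oxy}-3-methylbutyl]-2-methoxy-6-[(4-methyl-6-[(trimethylsilyl)oxy]-2-{[(trimethylsilyl)oxy]methyl}cyclohexa-1,5-dien-1-yl)oxy]benzoate (both epimers at the methyl-bearing carbon) | COc1c([C@@H](O[Si](C)(C)C(C)(C)C)CC(C)C)ccc(OC2=C(CO[Si](C)(C)C)CC(C)C=C2O[Si](C)(C)C)c1C(=O)OC(C)(C)C | intermediate (not isolated)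
19 | tert-butyl 3-[(1S)-1-{[tert-butyl(dimethyl)silyl]oxy}-3-methylbutyl]-6-(2-hydroxy-4-methyl-6-{[(trimethylsilyl)oxy]methyl}phenoxy)-2-methoxybenzoate | COc1c([C@@H](O[Si](C)(C)C(C)(C)C)CC(C)C)ccc(Oc2c(O)cc(C)cc2CO[Si](C)(C)C)c1C(=O)OC(C)(C)C | intermediate (not isolated)
20 | tert-butyl 3-[(1S)-1-{[tert-butyl(dimethyl)silyl]oxy}-3-methylbutyl]-6-[2-hydroxy-6-(hydroxymethyl)-4-methylphenoxy]-2-methoxybenzoate | COc1c([C@@H](O[Si](C)(C)C(C)(C)C)CC(C)C)ccc(Oc2c(O)cc(C)cc2CO)c1C(=O)OC(C)(C)C | intermediate
21 | trimethylsilyl 3-[(1S)-1-{[tert-butyl(dimethyl)silyl]oxy}-3-methylbutyl]-2-methoxy-6-(4-methyl-2-[(trimethylsilyl)oxy]-6-{[(trimethylsilyl)oxy]methyl}phenoxy)benzoate | COc1c([C@@H](O[Si](C)(C)C(C)(C)C)CC(C)C)ccc(Oc2c(O[Si](C)(C)C)cc(C)cc2CO[Si](C)(C)C)c1C(=O)O[Si](C)(C)C | intermediate (not isolated)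
22 | 6-[2-hydroxy-6-(hydroxymethyl)-4-methylphenoxy]-3-[(1S)-1-hydroxy-3-methylbutyl]-2-methoxybenzoic acid | COc1c([C@@H](O)CC(C)C)ccc(Oc2c(O)cc(C)cc2CO)c1C(=O)O | target

Total step count: 13 steps.
Longest linear sequence: 11 steps (steps 1–5 and 8–13, from 1); the bromo ketone 13 is made in 2 steps (steps 6 and 7) from 9.

Steps most likely to fail

Step 9. The enolate may acylate at the wrong carbonyl (5-exo closure onto the benzoate in spite of the tert-butyl group), or intermolecular aldol and Claisen condensation may outrun ring closure. The fallback forms the C1′–O bond on a preformed dione instead of closing the ring. It sets out from phenol 8. Commercial 5-methylcyclohexane-1,3-dione would be converted by diazo transfer (4-acetamidobenzenesulfonyl azide, Et3N, MeCN, rt) into 2-diazo-5-methylcyclohexane-1,3-dione F1. Slow addition of F1 to 8 and Rh2(OAc)4 (2 mol %) in 1,2-dichloroethane at 60–80 °C should give, by O–H insertion of the rhodium carbenoid into the phenol, the 2-aryloxy dione directly. The fallback comes back to the route at 15.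

Step 12. Proton abstraction may occur at the wrong site, or the palladium-mediated dehydrosilylation may stop short and return enone or oxidise the liberated benzylic alcohol. The fallback replaces it by selenoxide elimination and sets out from 17. Silylation (TMSCl, Et3N, CH2Cl2, 0 °C) should give the primary trimethylsilyl ether F2. Kinetic deprotonation with LiN(iPr)2 in THF at −78 °C and trapping with PhSeBr should give the α′-phenylselanyl ketone F3. Oxidation with H2O2 and pyridine in CH2Cl2 at 0 °C triggers syn-elimination of the selenoxide, and the resulting dienone tautomerises to the phenol. The fallback comes back to the route at 19, which is methanolysed to 20 as in step 12.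

Step 2. Facial discrimination may be insufficient (uncatalysed background addition to the electron-rich aldehyde), or β-hydride transfer from the Grignard reagent may reduce the aldehyde. The fallback sets the stereocentre by reduction and sets out from 2. Uncatalysed addition of 3 in THF at 0 °C should give the racemic carbinol F4. Oxidation with Dess–Martin periodinane in CH2Cl2 should give the aryl isobutyl ketone F5. Corey–Bakshi–Shibata reduction with (R)-2-methyl-CBS-oxazaborolidine [(3aR)-1-methyl-3,3-diphenyltetrahydro-1H,3H-pyrrolo[1,2-c][1,3,2]oxazaborole, 10 mol %] and BH3·SMe2 in THF at −20 °C should deliver hydride to the face that gives the (S)-alcohol (aryl as the large group). The fallback comes back to the route at 4.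

Further compounds

F1 | step 9 | 2-diazo-5-methylcyclohexane-1,3-dione | CC1CC(=O)C(=[N+]=[N-])C(=O)C1
F2 | step 12 | tert-butyl 3-[(1S)-1-{[tert-butyl(dimethyl)silyl]oxy}-3-methylbutyl]-2-methoxy-6-[(4-methyl-6-oxo-2-{[(trimethylsilyl)oxy]methyl}cyclohex-1-en-1-yl)oxy]benzoate (both epimers at the methyl-bearing carbon) | COc1c([C@@H](O[Si](C)(C)C(C)(C)C)CC(C)C)ccc(OC2=C(CO[Si](C)(C)C)CC(C)CC2=O)c1C(=O)OC(C)(C)C
F3 | step 12 | tert-butyl 3-[(1S)-1-{[tert-butyl(dimethyl)silyl]oxy}-3-methylbutyl]-2-methoxy-6-{[4-methyl-6-oxo-5-(phenylselanyl)-2-{[(trimethylsilyl)oxy]methyl}cyclohex-1-en-1-yl]oxy}benzoate (mixture of diastereomers) | COc1c([C@@H](O[Si](C)(C)C(C)(C)C)CC(C)C)ccc(OC2=C(CO[Si](C)(C)C)CC(C)C([Se]c3ccccc3)C2=O)c1C(=O)OC(C)(C)C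
F4 | step 2 | 1-{4-[(benzyloxy)methoxy]-2-methoxyphenyl}-3-methylbutan-1-ol (racemic) | COc1cc(OCOCc2ccccc2)ccc1C(O)CC(C)C
F5 | step 2 | 1-{4-[(benzyloxy)methoxy]-2-methoxyphenyl}-3-methylbutan-1-one | COc1cc(OCOCc2ccccc2)ccc1C(=O)CC(C)C
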